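**Retrosynthetic overview**
1. The central CH2 is disconnected to formaldehyde and two molecules of the monomer 7-acetyl-6,8-dihydroxy-4,4-dimethylnaphthalene-1,3-dione (Knoevenagel aldol condensation, then Michael addition); this coupling is the last step.
2. The monomer comes from its dimethyl ether, whose ring B (the 1,3-dione ring) is closed by intramolecular Friedel–Crafts acylation of an aryl β-keto ester onto ring A.
3. The β-keto ester comes from an α,α-dimethyl arylacetic acid and a malonate half ester; the acetyl group is placed between the two methoxy groups by directed ortho-lithiation.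
4. Ring A is bought as methyl 3,5-dimethoxyphenylacetate and its benzylic carbon is dimethylated first. Ring order: ring A (purchased), ring B (step 7), then union of the two bicycles (step 9).

Assumption: the target SMILES has no stereocentre and the molecule is achiral, so there is no enantiomer to select; the 1,3-dione intermediates are written in the diketo form although they are largely enolised.

**Step 1**
Reactants: 1 methyl 2-(3,5-dimethoxyphenyl)acetate; 2 iodomethane
Product: 3 methyl 2-(3,5-dimethoxyphenyl)-2-methylpropanoate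
Conditions: NaH (2.5 equiv), MeI (3 equiv), DMF, 0 °C to rt
Reagents that add atoms: iodomethane, CI
Why: Double enolate C-alkylation of the acidic benzylic ester position installs the gem-dimethyl group (the mono-methyl ester is deprotonated and alkylated again under the same conditions), and no stereocentre is formed.

**Step 2**
Reactants: 3 methyl 2-(3,5-dimethoxyphenyl)-2-methylpropanoate
Product: 4 2-(3,5-dimethoxyphenyl)-2-methylpropan-1-ol
Conditions: LiAlH4, THF, 0 °C to rt
Reagents that add atoms: none
Why: Hydride reduction of the ester to the neopentyl alcohol removes the only electrophilic group, so the substrate tolerates n-BuLi in step 3.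

**Step 3**
Reactants: 4 2-(3,5-dimethoxyphenyl)-2-methylpropan-1-ol; 5 acetaldehyde
Product: 7 (±)-1-[4-(1-hydroxy-2-methylpropan-2-yl)-2,6-dimethoxyphenyl]ethan-1-ol, via aryllithium alkoxide 6 (not isolated)
Conditions: n-BuLi (2.5 equiv), TMEDA, THF, 0 °C to rt; then MeCHO, −78 °C to rt; H2O
Reagents that add atoms: acetaldehyde, CC=O
Why: Directed ortho-metalation: after the hydroxyl is deprotonated, n-BuLi removes the ring proton flanked by both methoxy groups and the aryllithium adds to acetaldehyde, the new carbinol centre being formed as a racemate that is erased in step 4.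

**Step 4**
Reactants: 7 (±)-1-[4-(1-hydroxy-2-methylpropan-2-yl)-2,6-dimethoxyphenyl]ethan-1-ol
Product: 8 2-(4-acetyl-3,5-dimethoxyphenyl)-2-methylpropanal
Conditions: Dess–Martin periodinane (2.6 equiv), NaHCO3, CH2Cl2, rt
Reagents that add atoms: none
Why: Dess–Martin oxidation turns the secondary benzylic alcohol into the aryl methyl ketone and the primary alcohol into a non-enolisable aldehyde under buffered conditions that spare the acid-sensitive, electron-rich benzylic carbinol.

**Step 5**
Reactants: 8 2-(4-acetyl-3,5-dimethoxyphenyl)-2-methylpropanal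
Product: 9 2-(4-acetyl-3,5-dimethoxyphenyl)-2-methylpropanoic acid
Conditions: NaClO2, NaH2PO4, 2-methyl-2-butene, t-BuOH/H2O, rt
Reagents that add atoms: sodium chlorite, [Na+].[O-]Cl=O
Why: Pinnick oxidation takes the aldehyde selectively to the carboxylic acid, leaves the ketone alone, and the alkene scavenges HOCl before it can chlorinate the ring.

**Step 6**
Reactants: 9 2-(4-acetyl-3,5-dimethoxyphenyl)-2-methylpropanoic acid; 10 potassium 3-ethoxy-3-oxopropanoate (potassium ethyl malonate)
Product: 13 ethyl 4-(4-acetyl-3,5-dimethoxyphenyl)-4-methyl-3-oxopentanoate, via acyl imidazolide 11 (not isolated), via acylmalonic half ester 12 (not isolated)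
Conditions: CDI, THF, rt; then KO2CCH2CO2Et, MgCl2, Et3N, MeCN, rt to 50 °C; aq. HCl
Reagents that add atoms: potassium 3-ethoxy-3-oxopropanoate, [K+].[O-]C(=O)CC(=O)OCC
Why: Masamune–Brooks C-acylation (a decarboxylative Claisen-type condensation): the magnesium enolate of the malonate half ester attacks the acyl imidazolide and the adduct loses CO2 on acidic work-up, which needs no strong base and tolerates the aryl ketone.

**Step 7**
Reactants: 13 ethyl 4-(4-acetyl-3,5-dimethoxyphenyl)-4-methyl-3-oxopentanoate
Product: 14 7-acetyl-6,8-dimethoxy-4,4-dimethylnaphthalene-1,3(2H,4H)-dione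
Conditions: P2O5/MeSO3H (Eaton's reagent), rt to 40 °C
Reagents that add atoms: none
Why: Intramolecular Friedel–Crafts acylation: the acid-activated ester carbonyl attacks one of the two equivalent ring positions next to the quaternary carbon (each ortho and para to a methoxy group), the gem-dimethyl group favours six-membered closure, and ring B forms as a single regioisomer.

**Step 8**
Reactants: 14 7-acetyl-6,8-dimethoxy-4,4-dimethylnaphthalene-1,3(2H,4H)-dione
Product: 15 7-acetyl-6,8-dihydroxy-4,4-dimethylnaphthalene-1,3(2H,4H)-dione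
Conditions: BBr3 (5 equiv), CH2Cl2, −78 °C to rt; H2O
Reagents that add atoms: none
Why: Lewis acid ether cleavage: both methoxy groups sit ortho to a carbonyl, so chelation by BBr3 makes their demethylation fast while the ketones, the 1,3-dione and the quaternary carbon are inert.

**Step 9**
Reactants: 15 7-acetyl-6,8-dihydroxy-4,4-dimethylnaphthalene-1,3(2H,4H)-dione (2 equiv); 16 formaldehyde
Product: 19 2,2'-methylenebis[7-acetyl-3,6,8-trihydroxy-4,4-dimethylnaphthalen-1(4H)-one] (target), via hydroxymethyl aldol adduct 17 (not isolated), via methylidene trione 18 (not isolated)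
Conditions: 37% aq. CH2O (0.5 equiv), NaOAc, EtOH/H2O, rt
Reagents that add atoms: formaldehyde, C=O
Why: Knoevenagel aldol condensation of the acidic cyclic 1,3-dione with formaldehyde gives the 2-methylidene trione, a strong Michael acceptor that is captured at once by the enol of a second molecule of 15, and the half equivalent of formaldehyde stops the sequence at the methylene-bridged dimer without creating a stereocentre.

**Compound list**
1 | methyl 2-(3,5-dimethoxyphenyl)acetate | COC(=O)Cc1cc(OC)cc(OC)c1 | starting material
2 | iodomethane | CI | starting material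
3 | methyl 2-(3,5-dimethoxyphenyl)-2-methylpropanoate | COC(=O)C(C)(C)c1cc(OC)cc(OC)c1 | intermediate
4 | 2-(3,5-dimethoxyphenyl)-2-methylpropan-1-ol | OCC(C)(C)c1cc(OC)cc(OC)c1 | intermediate
5 | acetaldehyde | CC=O | starting material
6 | lithium 2-(4-lithio-3,5-dimethoxyphenyl)-2-methylpropan-1-olate | [Li]OCC(C)(C)c1cc(OC)c([Li])c(OC)c1 | intermediate (not isolated)
7 | (±)-1-[4-(1-hydroxy-2-methylpropan-2-yl)-2,6-dimethoxyphenyl]ethan-1-ol (racemic) | CC(O)c1c(OC)cc(cc1OC)C(C)(C)CO | intermediate
8 | 2-(4-acetyl-3,5-dimethoxyphenyl)-2-methylpropanal | CC(=O)c1c(OC)cc(cc1OC)C(C)(C)C=O | intermediate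
9 | 2-(4-acetyl-3,5-dimethoxyphenyl)-2-methylpropanoic acid | CC(=O)c1c(OC)cc(cc1OC)C(C)(C)C(O)=O | intermediate
10 | potassium 3-ethoxy-3-oxopropanoate (potassium ethyl malonate) | [K+].[O-]C(=O)CC(=O)OCC | starting material
11 | 1-[2-(4-acetyl-3,5-dimethoxyphenyl)-2-methylpropanoyl]-1H-imidazole | CC(=O)c1c(OC)cc(cc1OC)C(C)(C)C(=O)n1ccnc1 | intermediate (not isolated)
12 | 4-(4-acetyl-3,5-dimethoxyphenyl)-2-(ethoxycarbonyl)-4-methyl-3-oxopentanoic acid | CCOC(=O)C(C(O)=O)C(=O)C(C)(C)c1cc(OC)c(C(C)=O)c(OC)c1 | intermediate (not isolated)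
13 | ethyl 4-(4-acetyl-3,5-dimethoxyphenyl)-4-methyl-3-oxopentanoate | CCOC(=O)CC(=O)C(C)(C)c1cc(OC)c(C(C)=O)c(OC)c1 | intermediate
14 | 7-acetyl-6,8-dimethoxy-4,4-dimethylnaphthalene-1,3(2H,4H)-dione | CC(=O)c1c(OC)cc2c(c1OC)C(=O)CC(=O)C2(C)C | intermediate
15 | 7-acetyl-6,8-dihydroxy-4,4-dimethylnaphthalene-1,3(2H,4H)-dione | CC(=O)c1c(O)cc2c(c1O)C(=O)CC(=O)C2(C)C | intermediate
16 | formaldehyde | C=O | starting material
17 | 7-acetyl-6,8-dihydroxy-2-(hydroxymethyl)-4,4-dimethylnaphthalene-1,3(2H,4H)-dione | CC(=O)c1c(O)cc2c(c1O)C(=O)C(CO)C(=O)C2(C)C | intermediate (not isolated)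
18 | 7-acetyl-6,8-dihydroxy-4,4-dimethyl-2-methylidenenaphthalene-1,3(2H,4H)-dione | CC(=O)c1c(O)cc2c(c1O)C(=O)C(=C)C(=O)C2(C)C | intermediate (not isolated)
19 | 2,2'-methylenebis[7-acetyl-3,6,8-trihydroxy-4,4-dimethylnaphthalen-1(4H)-one] | CC(=O)c1c(O)cc2c(c1O)C(=O)C(CC1=C(O)C(C)(C)c3cc(O)c(C(C)=O)c(O)c3C1=O)=C(O)C2(C)C | target

**Count and risks**
Total step count: 9. Longest linear sequence: 9 steps (1 → 19); the last step joins two molecules of 15.

The three steps most likely to fail are steps 6, 7 and 9.

Step 6 (acyl transfer to a hindered, α-quaternary acyl imidazolide may be slow). The fallback sets out from aldehyde 8 and bypasses acid 9. A Reformatsky reaction of 8 with ethyl bromoacetate and zinc dust in THF at 50 °C adds to the aldehyde in preference to the hindered, twisted aryl methyl ketone and gives racemic ethyl 4-(4-acetyl-3,5-dimethoxyphenyl)-3-hydroxy-4-methylpentanoate F1. Dess–Martin oxidation of F1 then gives the β-keto ester, and the route is rejoined at 13.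

Step 7 (the acetyl group lowers ring nucleophilicity and could be lost by acid-induced deacylation before ring closure). The fallback sets out from 13 and reverses the order of deprotection and cyclisation. BBr3 in CH2Cl2 at −78 to 0 °C first gives ethyl 4-(4-acetyl-3,5-dihydroxyphenyl)-4-methyl-3-oxopentanoate F2. This much more nucleophilic resorcinol is then closed by intramolecular Friedel–Crafts (Nencki-type) acylation in MeSO3H at rt, run dilute to suppress intermolecular Pechmann condensation. The route is rejoined at 15, so 14 and step 8 are skipped.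

Step 9 (formaldehyde may over-react or give oligomers with the polyphenol). The fallback sets out from 15 and separates the two bond formations. A Mannich reaction of 15 with N,N-dimethylmethyleneiminium iodide (Eschenmoser's salt) in CH2Cl2 gives the isolable 7-acetyl-2-[(dimethylamino)methyl]-6,8-dihydroxy-4,4-dimethylnaphthalene-1,3(2H,4H)-dione F3. Warming F3 with one further equivalent of 15 in EtOH/AcOH at 60 °C eliminates dimethylamine to 18 in the presence of the nucleophile, and Michael addition gives the target, rejoining the route at 19.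

**Further compounds**
F1 | step 6 | ethyl 4-(4-acetyl-3,5-dimethoxyphenyl)-3-hydroxy-4-methylpentanoate (racemic) | CCOC(=O)CC(O)C(C)(C)c1cc(OC)c(C(C)=O)c(OC)c1
F2 | step 7 | ethyl 4-(4-acetyl-3,5-dihydroxyphenyl)-4-methyl-3-oxopentanoate | CCOC(=O)CC(=O)C(C)(C)c1cc(O)c(C(C)=O)c(O)c1
F3 | step 9 | 7-acetyl-2-[(dimethylamino)methyl]-6,8-dihydroxy-4,4-dimethylnaphthalene-1,3(2H,4H)-dione | CC(=O)c1c(O)cc2c(c1O)C(=O)C(CN(C)C)C(=O)C2(C)C
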